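**Retrosynthetic overview** (C1–C9 are the locants of the bicyclo[3.3.1]nonane core of the target)

1. Target 25 ← silyl ether 24 ← acyclic bis(β-dicarbonyl) compound 22 by one base-induced tandem Claisen cascade that makes C1–C9 and C2–C3; ring A (C1–C9–C5–C6–C7–C8) closes first and ring B (C1–C2–C3–C4–C5–C9) directly after it.
2. Enabling feature: C1 is a triacylmethane carbon (C2=O, C9=O, side-chain C=O) and C3 is the central carbon of the C2/C4 β-diketone of ring B, so both bonds are Claisen retrons. C5 is quaternary, so the C4 ketone enolizes only toward C3 and the C9 acyl donor (an S-tert-butyl thioester) cannot enolize.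
3. 22 ← auxiliary-controlled C5 prenylation and C1 acylation of 15 ← reductive Knoevenagel union (C5–C6) of aldehyde 9 with β-keto thioester 13.
4. 9 ← S-ethyl thioester 8 (Fukuyama reduction) ← thiolate cleavage of the Evans prenylation product 6 (sets C7), made from a mono-imide of 3,3-dimethylglutaric acid, whose five chain carbons become C6–C7–C8–C1–C2.
5. 13 ← γ-alkylation of S-tert-butyl 3-oxobutanethioate; the acyl group comes from (R)-2-methylbutanoic acid.

Key step: step 13

Remark: the enolized β-diketone of ring B is written as the 4-hydroxy-2-oxo tautomer, as in the target; the two enol forms interconvert, and all CIP descriptors refer to this tautomer.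

**Step 1**
Reactants: 1 3,3-dimethylglutaric anhydride; 2 (S)-4-benzyl-1,3-oxazolidin-2-one
Product: 3 5-[(4S)-4-benzyl-2-oxo-1,3-oxazolidin-3-yl]-3,3-dimethyl-5-oxopentanoic acid
Conditions: 2, n-BuLi, THF, −78 °C; then 1, −78 to 0 °C; aq. HCl
Reagents that add atoms: none
Why: N-acylation of the lithiated oxazolidinone by the symmetrical cyclic anhydride (anhydride ring opening) should give the mono-imide acid directly, and no selectivity is needed because the glutarate part is achiral.

**Step 2**
Reactants: 3 imide acid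
Product: 4 methyl 5-[(4S)-4-benzyl-2-oxo-1,3-oxazolidin-3-yl]-3,3-dimethyl-5-oxopentanoate
Conditions: MeI, K2CO3, DMF, 23 °C
Reagents that add atoms: iodomethane, CI
Why: carboxylate O-alkylation (SN2 esterification) should leave the imide untouched.

**Step 3**
Reactants: 4 imide ester; 5 prenyl bromide (1-bromo-3-methylbut-2-ene)
Product: 6 methyl (4S)-4-{[(4S)-4-benzyl-2-oxo-1,3-oxazolidin-3-yl]carbonyl}-3,3,7-trimethyloct-6-enoate
Conditions: NaHMDS, THF, −78 °C; then 5, −78 to −40 °C
Reagents that add atoms: none
Why: Evans alkylation, in which NaHMDS forms the chelated (Z)-sodium enolate of the imide (far more acidic than the ester α-CH2) and prenyl bromide adds to the face opposite the benzyl group, which sets the (4S) center that becomes C7.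

**Step 4**
Reactants: 6 alkylated imide; 7 ethanethiol
Product: 8 methyl (4S)-4-[(ethylsulfanyl)carbonyl]-3,3,7-trimethyloct-6-enoate
Conditions: 7 (3 equiv), n-BuLi (1.5 equiv), THF, 0 °C; then 6, 0 °C; aq. NH4Cl
Reagents that add atoms: none
Why: lithium ethanethiolate, a strong but weakly basic nucleophile, should attack the exocyclic imide carbonyl (acyl substitution, thiolate cleavage of an N-acyl oxazolidinone) and release the auxiliary without touching the methyl ester or epimerizing the α-center, which is shielded by the neighbouring quaternary carbon.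

**Step 5**
Reactants: 8 S-ethyl thioester
Product: 9 methyl (4S)-4-formyl-3,3,7-trimethyloct-6-enoate
Conditions: Et3SiH (3 equiv), Pd/C (10 wt %, 5 mol % Pd), acetone, 23 °C
Reagents that add atoms: none
Why: Fukuyama reduction, in which palladium inserts into the C–S bond and the acylpalladium species is reduced by the silane, should convert only the thioester into the aldehyde under neutral conditions, so the methyl ester, the trisubstituted alkene and the α-stereocenter (flanked by a quaternary carbon) are kept.

**Step 6**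
Reactants: 10 4-bromo-2-methylbutan-2-ol
Product: 11 [(4-bromo-2-methylbutan-2-yl)oxy]triethylsilane
Conditions: TESOTf, 2,6-lutidine, CH2Cl2, −78 to 0 °C
Reagents that add atoms: triethylsilyl trifluoromethanesulfonate, CC[Si](CC)(CC)OS(=O)(=O)C(F)(F)F
Why: silylation of the tertiary alcohol with the silyl triflate; the silyl ether later prevents an alkoxide from adding to the C4 ketone and triggering retro-Claisen cleavage.

**Step 7**
Reactants: 12 S-tert-butyl 3-oxobutanethioate; 11 bromide
Product: 13 S-tert-butyl 7-methyl-3-oxo-7-[(triethylsilyl)oxy]octanethioate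
Conditions: LDA (2.1 equiv), THF, 0 °C; then 11, DMPU, 0 to 23 °C; aq. NH4Cl
Reagents that add atoms: none
Why: γ-alkylation of the β-keto thioester dianion, in which the more basic terminal enolate carbon attacks the primary bromide.

**Step 8**
Reactants: 9 aldehyde; 13 β-keto thioester
Product: 15 methyl (4R)-4-{2-[(tert-butylsulfanyl)carbonyl]-7-methyl-3-oxo-7-[(triethylsilyl)oxy]octyl}-3,3,7-trimethyloct-6-enoate (epimer mixture at the thioester-bearing carbon), via alkylidene thioester 14 (not isolated)
Conditions: piperidine (10 mol %), AcOH (10 mol %), Hantzsch ester (1.3 equiv), 4 Å molecular sieves, toluene, 40 °C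
Reagents that add atoms: none
Why: amine-catalysed Knoevenagel condensation followed in the same flask by conjugate transfer hydrogenation of the doubly activated alkene 14 by the Hantzsch ester (reductive alkylation); nothing basic enough to epimerize the hindered aldehyde α-center is present, and the new center is made quaternary later.

**Step 9**
Reactants: 16 (R)-2-methylbutanoic acid
Product: 17 (2R)-1-(1H-imidazol-1-yl)-2-methylbutan-1-one
Conditions: 1,1'-carbonyldiimidazole, THF, 23 °C; used as a solution
Reagents that add atoms: 1,1'-carbonyldiimidazole, O=C(n1ccnc1)n1ccnc1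
Why: acid activation as the acyl imidazole does not pass through a ketene, so the α-stereocenter should be kept.

**Step 10**
Reactants: 15 keto thioester ester; 17 acyl imidazole
Product: 18 methyl (4R)-4-{2-[(tert-butylsulfanyl)carbonyl]-7-methyl-3-oxo-7-[(triethylsilyl)oxy]octyl}-3,3,7-trimethyl-2-[(2R)-2-methylbutanoyl]oct-6-enoate (epimer mixture at both acidic carbons)
Conditions: LDA (2.1 equiv), THF, −78 °C; then 17, −78 to −30 °C; aq. NH4Cl
Reagents that add atoms: none
Why: crossed Claisen-type C-acylation of an ester enolate, in which the first equivalent of LDA converts the β-keto thioester into its enolate (protecting ketone and thioester), the second forms the methyl ester enolate that adds to 17, and the released imidazolide deprotonates the new β-keto ester.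

**Step 11**
Reactants: 18 bis(β-dicarbonyl) compound; 19 L-valine tert-butyl ester
Product: 20 (Z)-β-enamino thioester of 18, in which the C4 ketone is replaced by C4(NH–CH(iPr)CO2tBu)=C5 with the N–H cis to the thioester carbonyl
Conditions: 19 (1.5 equiv), AcOH (cat.), 4 Å molecular sieves, benzene, 50 °C
Reagents that add atoms: none
Why: enamine condensation of the α-monosubstituted β-keto thioester with the primary amine should give the hydrogen-bonded (Z)-enamine, while the acyl ketone flanked by two branched carbons does not condense.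

**Step 12**
Reactants: 20 enamine; 5 prenyl bromide
Product: 22 methyl (4R)-4-{(2S)-2-[(tert-butylsulfanyl)carbonyl]-7-methyl-2-(3-methylbut-2-en-1-yl)-3-oxo-7-[(triethylsilyl)oxy]octyl}-3,3,7-trimethyl-2-[(2R)-2-methylbutanoyl]oct-6-enoate (epimer mixture only at C1), via prenylated imine 21 (not isolated)
Conditions: LDA (2.2 equiv), THF (no HMPA), −78 °C; then 5, −78 to −45 °C; then AcOH/NaOAc buffer (pH 4.5), THF/H2O, 23 °C
Reagents that add atoms: water, O
Why: chiral lithioenamine alkylation with the valine ester auxiliary, in which lithium is held by the nitrogen, the thioester carbonyl and the auxiliary ester, the isopropyl group covers one face, and prenyl bromide should enter from the lithium-bearing face anti to isopropyl to set the quaternary (S) center that becomes C5; the hindered enolate of the other β-keto ester is a spectator, and mild hydrolysis of 21 returns ketone and auxiliary.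

**Step 13**
Reactants: 22 acyclic precursor
Product: 24 (1S,5S,7R)-4-hydroxy-8,8-dimethyl-1-[(2R)-2-methylbutanoyl]-5,7-bis(3-methylbut-2-en-1-yl)-3-{3-methyl-3-[(triethylsilyl)oxy]butyl}bicyclo[3.3.1]non-3-ene-2,9-dione, via triacylmethane cyclohexanone 23 (not isolated)
Conditions: KHMDS (3.3 equiv), THF (0.01 M), −78 to 0 °C; aq. NH4Cl
Reagents that add atoms: none
Why: Proposed new method: KHMDS forms the bis-enolate of 22 (the C1 β-keto ester enolate and the C3 enolate of the C4 ketone); the C1 enolate adds to the C9 thioester and expels tert-butylthiolate to give the non-enolizable triacylmethane 23, whose waiting C3 enolate adds to the C2 methyl ester, expels methoxide and is deprotonated at the new C3–H, which makes the sequence irreversible. The closest known reaction types are the Dieckmann closure of a ketone enolate onto an ester at a quaternary carbon that completes bicyclo[3.3.1]nonane-2,4,9-triones, and domino Dieckmann cyclizations of acyclic keto diesters; the new element is a first C-acylation by a stabilized β-keto ester enolate, which is why C9 is a thioester (better acyl donor, weakly basic leaving group), so that this step is only slightly uphill and reversible. Ring A (C1–C9–C5–C6–C7–C8) closes 6-exo-trig through a chair with both prenyl groups equatorial, and ring B (C1–C2–C3–C4–C5–C9) closes 6-exo-trig between two groups that must both be axial on ring A. The only new stereocenter, C1, is fixed by C5: the bridge can form only when the C1–C2 bond is cis to the C5–C4 bond, and the epimer of 23 with the ester trans should revert by thiolate-induced retro-Claisen opening and be funnelled through the productive one; C5, C7 and the side-chain center are not touched, because the acyl ketone is masked as its enolate until C1 is quaternary and then has only a hindered methine. The selectivities needed are C- over O-acylation and ring A before ring B, and both follow from ring size: O-attack of the C1 enolate on C9, or attack of C3 on C2 before the C1–C9 bond exists, would have to close an eight-membered ring.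

**Step 14**
Reactants: 24 silyl ether
Product: 25 (1S,5S,7R)-4-hydroxy-3-(3-hydroxy-3-methylbutyl)-8,8-dimethyl-1-[(2R)-2-methylbutanoyl]-5,7-bis(3-methylbut-2-en-1-yl)bicyclo[3.3.1]non-3-ene-2,9-dione (CNP0326306.1)
Conditions: HF·pyridine, pyridine, THF, 0 °C
Reagents that add atoms: none
Why: fluoride-mediated cleavage of the tertiary triethylsilyl ether under buffered, non-acidic conditions should avoid dehydrative cyclization of the tertiary alcohol onto the enol.

**Compound list**

1 | 3,3-dimethylglutaric anhydride | CC1(C)CC(=O)OC(=O)C1 | starting material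
2 | (S)-4-benzyl-1,3-oxazolidin-2-one | O=C1N[C@@H](Cc2ccccc2)CO1 | starting material
3 | 5-[(4S)-4-benzyl-2-oxo-1,3-oxazolidin-3-yl]-3,3-dimethyl-5-oxopentanoic acid | OC(=O)CC(C)(C)CC(=O)N1[C@@H](Cc2ccccc2)COC1=O | intermediate
4 | methyl 5-[(4S)-4-benzyl-2-oxo-1,3-oxazolidin-3-yl]-3,3-dimethyl-5-oxopentanoate | COC(=O)CC(C)(C)CC(=O)N1[C@@H](Cc2ccccc2)COC1=O | intermediate
5 | prenyl bromide (1-bromo-3-methylbut-2-ene) | CC(C)=CCBr | starting material
6 | methyl (4S)-4-{[(4S)-4-benzyl-2-oxo-1,3-oxazolidin-3-yl]carbonyl}-3,3,7-trimethyloct-6-enoate | COC(=O)CC(C)(C)[C@H](CC=C(C)C)C(=O)N1[C@@H](Cc2ccccc2)COC1=O | intermediate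
7 | ethanethiol | CCS | starting material
8 | methyl (4S)-4-[(ethylsulfanyl)carbonyl]-3,3,7-trimethyloct-6-enoate | COC(=O)CC(C)(C)[C@H](CC=C(C)C)C(=O)SCC | intermediate
9 | methyl (4S)-4-formyl-3,3,7-trimethyloct-6-enoate | COC(=O)CC(C)(C)[C@H](CC=C(C)C)C=O | intermediate
10 | 4-bromo-2-methylbutan-2-ol | CC(C)(O)CCBr | starting material
11 | [(4-bromo-2-methylbutan-2-yl)oxy]triethylsilane | CC[Si](CC)(CC)OC(C)(C)CCBr | intermediate
12 | S-tert-butyl 3-oxobutanethioate | CC(=O)CC(=O)SC(C)(C)C | starting material
13 | S-tert-butyl 7-methyl-3-oxo-7-[(triethylsilyl)oxy]octanethioate | CC(C)(C)SC(=O)CC(=O)CCCC(C)(C)O[Si](CC)(CC)CC | intermediate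
14 | methyl (4R)-4-{2-[(tert-butylsulfanyl)carbonyl]-7-methyl-3-oxo-7-[(triethylsilyl)oxy]oct-1-en-1-yl}-3,3,7-trimethyloct-6-enoate (E/Z mixture) | COC(=O)CC(C)(C)[C@H](CC=C(C)C)C=C(C(=O)SC(C)(C)C)C(=O)CCCC(C)(C)O[Si](CC)(CC)CC | intermediate
15 | methyl (4R)-4-{2-[(tert-butylsulfanyl)carbonyl]-7-methyl-3-oxo-7-[(triethylsilyl)oxy]octyl}-3,3,7-trimethyloct-6-enoate | COC(=O)CC(C)(C)[C@H](CC=C(C)C)CC(C(=O)SC(C)(C)C)C(=O)CCCC(C)(C)O[Si](CC)(CC)CC | intermediate
16 | (R)-2-methylbutanoic acid | CC[C@@H](C)C(=O)O | starting material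
17 | (2R)-1-(1H-imidazol-1-yl)-2-methylbutan-1-one | CC[C@@H](C)C(=O)n1ccnc1 | intermediate
18 | methyl (4R)-4-{2-[(tert-butylsulfanyl)carbonyl]-7-methyl-3-oxo-7-[(triethylsilyl)oxy]octyl}-3,3,7-trimethyl-2-[(2R)-2-methylbutanoyl]oct-6-enoate | CC[C@@H](C)C(=O)C(C(=O)OC)C(C)(C)[C@H](CC=C(C)C)CC(C(=O)SC(C)(C)C)C(=O)CCCC(C)(C)O[Si](CC)(CC)CC | intermediate
19 | L-valine tert-butyl ester | CC(C)[C@H](N)C(=O)OC(C)(C)C | starting material
20 | (Z)-β-enamino thioester of 18 with 19 | CC[C@@H](C)C(=O)C(C(=O)OC)C(C)(C)[C@H](CC=C(C)C)C/C(C(=O)SC(C)(C)C)=C(\CCCC(C)(C)O[Si](CC)(CC)CC)N[C@@H](C(C)C)C(=O)OC(C)(C)C | intermediate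
21 | C5-prenylated imine of 22 with 19 | CC[C@@H](C)C(=O)C(C(=O)OC)C(C)(C)[C@H](CC=C(C)C)C[C@](CC=C(C)C)(C(=O)SC(C)(C)C)C(CCCC(C)(C)O[Si](CC)(CC)CC)=N[C@@H](C(C)C)C(=O)OC(C)(C)C | intermediate
22 | methyl (4R)-4-{(2S)-2-[(tert-butylsulfanyl)carbonyl]-7-methyl-2-(3-methylbut-2-en-1-yl)-3-oxo-7-[(triethylsilyl)oxy]octyl}-3,3,7-trimethyl-2-[(2R)-2-methylbutanoyl]oct-6-enoate | CC[C@@H](C)C(=O)C(C(=O)OC)C(C)(C)[C@H](CC=C(C)C)C[C@](CC=C(C)C)(C(=O)SC(C)(C)C)C(=O)CCCC(C)(C)O[Si](CC)(CC)CC | intermediate
23 | methyl (1R,3S,5R)-6,6-dimethyl-1-[(2R)-2-methylbutanoyl]-3,5-bis(3-methylbut-2-en-1-yl)-3-{5-methyl-5-[(triethylsilyl)oxy]hexanoyl}-2-oxocyclohexane-1-carboxylate | CC[C@@H](C)C(=O)[C@@]1(C(=O)OC)C(=O)[C@](CC=C(C)C)(C(=O)CCCC(C)(C)O[Si](CC)(CC)CC)C[C@@H](CC=C(C)C)C1(C)C | intermediate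
24 | (1S,5S,7R)-4-hydroxy-8,8-dimethyl-1-[(2R)-2-methylbutanoyl]-5,7-bis(3-methylbut-2-en-1-yl)-3-{3-methyl-3-[(triethylsilyl)oxy]butyl}bicyclo[3.3.1]non-3-ene-2,9-dione | CC[C@@H](C)C(=O)[C@]12C(=O)C(CCC(C)(C)O[Si](CC)(CC)CC)=C(O)[C@](CC=C(C)C)(C[C@@H](CC=C(C)C)C1(C)C)C2=O | intermediate
25 | (1S,5S,7R)-4-hydroxy-3-(3-hydroxy-3-methylbutyl)-8,8-dimethyl-1-[(2R)-2-methylbutanoyl]-5,7-bis(3-methylbut-2-en-1-yl)bicyclo[3.3.1]non-3-ene-2,9-dione | CC[C@@H](C)C(=O)[C@]12C(=O)C(CCC(C)(C)O)=C(O)[C@](CC=C(C)C)(C[C@@H](CC=C(C)C)C1(C)C)C2=O | target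

**Step count and risks**

Total steps: 14. Longest linear sequence: 11 steps (steps 1, 2, 3, 4, 5, 8, 10, 11, 12, 13, 14).

Steps most likely to fail:

Step 13. The first C-acylation may remain on the enolate side of its equilibrium, or ring A may close mainly with the ester trans to the C4 arm. In that case acyl transfer from C1 to C3, or loss of the 2-methylbutanoyl group by thiolate or methoxide attack, would compete with closure of ring B. The fallback builds the two bonds one at a time with known reactions, sets out from 15 and comes back at 24. 15 is condensed with 19 as in step 11 to the (Z)-enamine F1, which is lithiated and prenylated as in step 12 to the prenylated imine F2 and hydrolysed to the C5-quaternary keto thioester F3. Dieckmann cyclization of F3 (KOtBu, THF, 0 °C; ester enolate onto the thioester) gives the enolizable cyclic β-keto ester F4, which is a thermodynamically driven closure of the C1–C9 bond. Magnesium-mediated C-acylation of F4 (MgCl2, pyridine, CH2Cl2, 0 °C) with (2R)-2-methylbutanoyl chloride F5, made from 16 with oxalyl chloride and catalytic DMF, should give 23, with the acyl group entering anti to the C4 arm. 23 is then isolated and closed to 24 with KOtBu in THF (Dieckmann-type attack of the C3 enolate on the C2 ester).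

Step 12. Facial selectivity may be poor, or the second lithium enolate in the molecule may disturb the chelated lithioenamine, so that C5 forms as a mixture or conversion stalls. The fallback gives up reagent control, sets out from 18 (step 11 is skipped) and comes back at 24. Prenylation of 18 with K2CO3 and 5 in acetone should occur only at the less hindered thioester-bearing carbon and give 22 together with its C5 epimer F6. The mixture is taken through step 13. F6 should cyclize to the diastereomeric bicycle F7, which carries the C7 prenyl group on the endo face, and F7 is separated from 24 by chromatography at this rigid bicyclic stage.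

Step 10. Proton transfer from the new, more acidic β-keto ester to unreacted ester enolate, O-acylation of the thioester enolate, or attack of the acyl imidazole by the amide base may hold conversion low. The fallback replaces acylation by aldol addition and oxidation, sets out from 16 and 15 and comes back at 18. 16 is reduced with BH3·SMe2 to (2R)-2-methylbutan-1-ol F8, which is oxidized (TEMPO, PhI(OAc)2, CH2Cl2, 0 °C) to (2R)-2-methylbutanal F9 and used cold at once. Addition of the dilithio derivative of 15 (LDA, 2.1 equiv, THF, −78 °C) to F9 gives the non-acidic β-hydroxy ester F10 as a mixture of carbinol epimers. Dess–Martin oxidation of F10 then gives 18.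

**Further compounds**

F1 | step 13 | (Z)-β-enamino thioester of 15 with 19 | COC(=O)CC(C)(C)[C@H](CC=C(C)C)C/C(C(=O)SC(C)(C)C)=C(\CCCC(C)(C)O[Si](CC)(CC)CC)N[C@@H](C(C)C)C(=O)OC(C)(C)C
F2 | step 13 | C5-prenylated imine of F3 with 19 | COC(=O)CC(C)(C)[C@H](CC=C(C)C)C[C@](CC=C(C)C)(C(=O)SC(C)(C)C)C(CCCC(C)(C)O[Si](CC)(CC)CC)=N[C@@H](C(C)C)C(=O)OC(C)(C)C
F3 | step 13 | methyl (4R)-4-{(2S)-2-[(tert-butylsulfanyl)carbonyl]-7-methyl-2-(3-methylbut-2-en-1-yl)-3-oxo-7-[(triethylsilyl)oxy]octyl}-3,3,7-trimethyloct-6-enoate | COC(=O)CC(C)(C)[C@H](CC=C(C)C)C[C@](CC=C(C)C)(C(=O)SC(C)(C)C)C(=O)CCCC(C)(C)O[Si](CC)(CC)CC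
F4 | step 13 | methyl (3S,5R)-6,6-dimethyl-3,5-bis(3-methylbut-2-en-1-yl)-3-{5-methyl-5-[(triethylsilyl)oxy]hexanoyl}-2-oxocyclohexane-1-carboxylate | COC(=O)C1C(=O)[C@](CC=C(C)C)(C(=O)CCCC(C)(C)O[Si](CC)(CC)CC)C[C@@H](CC=C(C)C)C1(C)C
F5 | step 13 | (2R)-2-methylbutanoyl chloride | CC[C@@H](C)C(Cl)=O
F6 | step 12 | methyl (4R)-4-{(2R)-2-[(tert-butylsulfanyl)carbonyl]-7-methyl-2-(3-methylbut-2-en-1-yl)-3-oxo-7-[(triethylsilyl)oxy]octyl}-3,3,7-trimethyl-2-[(2R)-2-methylbutanoyl]oct-6-enoate | CC[C@@H](C)C(=O)C(C(=O)OC)C(C)(C)[C@H](CC=C(C)C)C[C@@](CC=C(C)C)(C(=O)SC(C)(C)C)C(=O)CCCC(C)(C)O[Si](CC)(CC)CC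
F7 | step 12 | (1R,5R,7R)-4-hydroxy-8,8-dimethyl-1-[(2R)-2-methylbutanoyl]-5,7-bis(3-methylbut-2-en-1-yl)-3-{3-methyl-3-[(triethylsilyl)oxy]butyl}bicyclo[3.3.1]non-3-ene-2,9-dione | CC[C@@H](C)C(=O)[C@@]12C(=O)C(CCC(C)(C)O[Si](CC)(CC)CC)=C(O)[C@@](CC=C(C)C)(C[C@@H](CC=C(C)C)C1(C)C)C2=O
F8 | step 10 | (2R)-2-methylbutan-1-ol | CC[C@@H](C)CO
F9 | step 10 | (2R)-2-methylbutanal | CC[C@@H](C)C=O
F10 | step 10 | methyl (4R)-4-{2-[(tert-butylsulfanyl)carbonyl]-7-methyl-3-oxo-7-[(triethylsilyl)oxy]octyl}-2-[(2R)-1-hydroxy-2-methylbutyl]-3,3,7-trimethyloct-6-enoate | CC[C@@H](C)C(O)C(C(=O)OC)C(C)(C)[C@H](CC=C(C)C)CC(C(=O)SC(C)(C)C)C(=O)CCCC(C)(C)O[Si](CC)(CC)CC
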